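**Retrosynthetic overview** (indane numbering: C1 carries the exocyclic alkene to Cα and ring E, C2 carries ring D, C3 carries ring C, ring A is fused at C3a–C7a with oxygen at C4 and C6, ring B is the five-membered ring)

1. The strategy rests on one feature: the 2-hydroxyl of ring C lies three atoms from C1 (O–C2'–C1'–C3–C2–C1), so ring C, C3, C2 and C1 are the atoms of a 7-alkoxy-3,4-dihydrocoumarin and this oxygen can hold C1 as a temporary lactone.
2. Target ⇐ BCl3 removal of seven isopropyl ethers ⇐ syn dehydration of the C1 carbinol ⇐ benzylcerium (ring E) addition to the 2,3-trans indanone.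
3. Ring B (C1–C7a) ⇐ Parham closure of the ring A bromide onto a morpholine amide obtained by opening the lactone. The trans lactone maps onto the cis indanone, so C2 is equilibrated next to the C1 ketone.
4. Lactone ⇐ C2–C3 and O–C1 bonds from the ring C ortho-quinone methide (methide carbon C3 bearing bromo ring A, from a sulfone) and the ammonium enolate of the ring D acetic acid.
5. Ring order: rings A, C, D and E come from aromatic starting materials; temporary lactone ring (step 7), opened (step 8), then ring B (step 10).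

Key step: step 7

Assumption: the annulation is taken to follow the usual isothiourea model (bond formation on the enolate face remote from the catalyst phenyl group, anti Michael approach), which assigns (R)-benzotetramisole to the (3R,4S)-lactone; if the syn approach prevailed, (S)-benzotetramisole would be used and nothing else changes, because C2 of the indane is reset in step 10.

**Route**

Step 1
Reactants: 1 5-bromoresorcinol
Product: 2 1-bromo-3,5-diisopropoxybenzene
Conditions: 2-bromopropane, K2CO3, DMF, 60 °C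
Reagents that add atoms: 2-bromopropane, CC(C)Br
Why: Williamson ether synthesis on both phenols; the aryl bromide is inert to carbonate.

Step 2
Reactants: 2 1-bromo-3,5-diisopropoxybenzene
Product: 3 1-bromo-2-iodo-3,5-diisopropoxybenzene
Conditions: N-iodosuccinimide, CF3CO2H (cat.), MeCN, 0 °C → rt
Reagents that add atoms: N-iodosuccinimide, O=C1CCC(=O)N1I
Why: electrophilic aromatic iodination should go ortho to bromine and para to an isopropoxy group, the usual site in 5-substituted resorcinol diethers (the carbon between the two ethers is more crowded); iodine marks the future C3a and bromine stays for C7a.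

Step 3
Reactants: 4 2,4-dihydroxybenzaldehyde
Product: 5 2-hydroxy-4-isopropoxybenzaldehyde
Conditions: 2-bromopropane (1.2 equiv), K2CO3 (1.05 equiv), KI (cat.), DMF, 50 °C
Reagents that add atoms: 2-bromopropane, CC(C)Br
Why: selective Williamson etherification of the 4-hydroxyl, because the 2-hydroxyl is hydrogen-bonded to the aldehyde and its phenoxide is the weaker nucleophile.

Step 4
Reactants: 3 1-bromo-2-iodo-3,5-diisopropoxybenzene; 5 2-hydroxy-4-isopropoxybenzaldehyde
Product: 7 2-[(2-bromo-4,6-diisopropoxyphenyl)(hydroxy)methyl]-5-isopropoxyphenol (racemic), via arylmagnesium chloride 6 (not isolated)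
Conditions: 3, i-PrMgCl·LiCl, THF, −30 °C; 5 pretreated with NaH (THF, 0 °C) then added, −30 → 0 °C; aq NH4Cl
Reagents that add atoms: none
Why: iodine–magnesium exchange is selective for iodide over bromide and the ortho-bromo arylmagnesium is stable below 0 °C, and Grignard 1,2-addition to the aldehyde of the sodium phenoxide gives the ortho-hydroxy benzhydrol; the carbinol centre (future C3) is racemic and is planarised in step 7.

Step 5
Reactants: 7 2-[(2-bromo-4,6-diisopropoxyphenyl)(hydroxy)methyl]-5-isopropoxyphenol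
Product: 8 2-[(2-bromo-4,6-diisopropoxyphenyl)(4-methylbenzenesulfonyl)methyl]-5-isopropoxyphenol (racemic)
Conditions: 4-MeC6H4SO2H (1.5 equiv), CH2Cl2, rt
Reagents that add atoms: p-toluenesulfinic acid, Cc1ccc(cc1)S(=O)O
Why: acid-promoted ionisation of the doubly activated benzhydrol and capture of the cation by sulfinate at sulfur (SN1-type sulfone formation), the standard preparation of 2-(sulfonylmethyl)phenols as quinone methide precursors.

Step 6
Reactants: 9 (3,5-dihydroxyphenyl)acetic acid
Product: 11 2-(3,5-diisopropoxyphenyl)acetic acid, via isopropyl ester 10 (not isolated)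
Conditions: 2-bromopropane, K2CO3, DMF, 60 °C; then NaOH, MeOH/H2O, 60 °C; HCl
Reagents that add atoms: 2-bromopropane, CC(C)Br; sodium hydroxide, [Na+].[OH-]
Why: exhaustive O-alkylation (Williamson ether synthesis and carboxylate alkylation) followed by saponification, which cleaves only the ester.

Step 7
Reactants: 8 2-[(2-bromo-4,6-diisopropoxyphenyl)(4-methylbenzenesulfonyl)methyl]-5-isopropoxyphenol; 11 2-(3,5-diisopropoxyphenyl)acetic acid
Product: 14 (3R,4S)-4-(2-bromo-4,6-diisopropoxyphenyl)-3-(3,5-diisopropoxyphenyl)-7-isopropoxy-3,4-dihydro-2H-chromen-2-one (trans), via mixed pivalic anhydride 12 (not isolated), via ortho-quinone methide 13 (not isolated)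
Conditions: 11 (2 equiv), t-BuCOCl (2 equiv), i-Pr2NEt (4 equiv), CH2Cl2, 0 °C; then (R)-benzotetramisole (C15H12N2S, 20 mol%), 8, Cs2CO3 (1.5 equiv), 0 °C → rt
Reagents that add atoms: none
Why: Cs2CO3 eliminates sulfinate from 8 to give the E-configured ortho-quinone methide 13, while the catalyst is acylated by 12 and deprotonated to the Z-ammonium enolate (oxygen held syn to sulfur), which adds through C2 to the methide carbon C3; the phenoxide then attacks the acyl ammonium, forming the O–C1 bond and releasing the catalyst. The closest known reaction type is the isothiourea-catalysed Michael addition–lactonisation (formal (4+2) annulation) of C1-ammonium enolates with ortho-quinone methides released from 2-(sulfonylmethyl)phenols. The only ring closed is the six-membered lactone, by 6-exo-trig acyl substitution of the phenoxide on the acyl ammonium carbon. C2 (lactone C3, R) is set by the catalyst, whose pseudoaxial phenyl group covers one enolate face, and C3 (lactone C4, S) by the anti approach in which the quinone methide ring lies over the cationic catalyst and ring A, outside on the E-methide, turns away from ring D; the trans adduct is also the more stable lactone. The step needs facial selectivity at C3 only, since C2 is re-equilibrated in step 10 (the trans lactone maps onto the cis indanone); this is secured by the single E geometry of 13, imposed by the twisted, doubly ortho-substituted ring A, together with catalyst control of the enolate face, and the minor syn adduct, which has the opposite C3 configuration, is removed by crystallisation before any base treatment. The C7a bromine is inert here and is kept for ring B.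

Step 8
Reactants: 14 (3R,4S)-lactone
Product: 15 (2R,3S)-3-(2-bromo-4,6-diisopropoxyphenyl)-2-(3,5-diisopropoxyphenyl)-3-(2-hydroxy-4-isopropoxyphenyl)-1-(morpholin-4-yl)propan-1-one
Conditions: morpholine (5 equiv), THF, 50 °C
Reagents that add atoms: morpholine, C1COCCN1
Why: aminolysis of the aryl ester lactone opens the tether before any organometallic meets its acidic C2–H (α to an aryl ester and benzylic, which would be deprotonated and fragment to a ketene), and gives an amide that stops at the ketone stage on aryllithium addition.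

Step 9
Reactants: 15 phenol amide
Product: 16 (2R,3S)-3-(2-bromo-4,6-diisopropoxyphenyl)-3-(2,4-diisopropoxyphenyl)-2-(3,5-diisopropoxyphenyl)-1-(morpholin-4-yl)propan-1-one
Conditions: 2-iodopropane, Cs2CO3, DMF, 50 °C
Reagents that add atoms: 2-iodopropane, CC(C)I
Why: Williamson etherification of the hindered phenol; carbonate does not deprotonate the amide α-carbon.

Step 10
Reactants: 16 bromo amide
Product: 20 (2S,3S)-3-(2,4-diisopropoxyphenyl)-2-(3,5-diisopropoxyphenyl)-4,6-diisopropoxy-2,3-dihydro-1H-inden-1-one (trans), via aryllithium 17 (not isolated), via lithium hemiaminal alkoxide 18 (not isolated), via cis-indanone 19 (not isolated)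
Conditions: t-BuLi (2.2 equiv), THF, −78 °C; aq NH4Cl; crude product, DBU (C9H16N2, 0.3 equiv), CH2Cl2, rt, under N2
Reagents that add atoms: none
Why: Parham cyclisation, in which bromine–lithium exchange at −78 °C outruns deprotonation, the aryllithium closes ring B by 5-exo-trig attack on the amide and the stable tetrahedral adduct collapses on quench to the cis-indanone; DBU then enolises C2 (α to the ketone and benzylic) and equilibration should leave the 2,3-trans isomer with the aryl groups anti (C2 becomes S), while C3 is not α to the carbonyl and is untouched.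

Step 11
Reactants: 21 vanillin
Product: 22 4-isopropoxy-3-methoxybenzaldehyde
Conditions: 2-bromopropane, K2CO3, DMF, 60 °C
Reagents that add atoms: 2-bromopropane, CC(C)Br
Why: Williamson ether synthesis on the single phenol.

Step 12
Reactants: 22 4-isopropoxy-3-methoxybenzaldehyde
Product: 23 (4-isopropoxy-3-methoxyphenyl)methanol
Conditions: NaBH4, MeOH, 0 °C
Reagents that add atoms: none
Why: borohydride reduction of an aromatic aldehyde.

Step 13
Reactants: 23 (4-isopropoxy-3-methoxyphenyl)methanol
Product: 24 4-(chloromethyl)-1-isopropoxy-2-methoxybenzene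
Conditions: SOCl2, CH2Cl2, 0 °C → rt
Reagents that add atoms: thionyl chloride, O=S(Cl)Cl
Why: chlorodehydroxylation of an electron-rich benzylic alcohol through its chlorosulfite.

Step 14
Reactants: 20 trans-indanone; 24 4-(chloromethyl)-1-isopropoxy-2-methoxybenzene
Product: 26 (1R,2S,3S)-1-(4-isopropoxy-3-methoxybenzyl)-3-(2,4-diisopropoxyphenyl)-2-(3,5-diisopropoxyphenyl)-4,6-diisopropoxy-2,3-dihydro-1H-inden-1-ol, via benzylmagnesium chloride 25 (not isolated)
Conditions: 24, Mg, THF, 0 °C; anhydrous CeCl3, THF, −78 °C; then 20, −78 → 0 °C; aq NH4Cl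
Reagents that add atoms: none
Why: organocerium 1,2-addition (Imamoto conditions) suppresses enolisation at C2, and the benzyl group should enter C1 anti to ring D on the adjacent C2, leaving the hydroxyl cis to ring D and trans to H2; this C1 centre is removed in step 15 and serves only to direct the elimination.

Step 15
Reactants: 26 tertiary carbinol
Product: 27 (1E,2S,3S)-1-(4-isopropoxy-3-methoxybenzylidene)-3-(2,4-diisopropoxyphenyl)-2-(3,5-diisopropoxyphenyl)-4,6-diisopropoxy-2,3-dihydro-1H-indene
Conditions: Burgess reagent (Et3N+SO2N−CO2Me), toluene, 50 °C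
Reagents that add atoms: none
Why: Burgess dehydration is a syn elimination through a cyclic sulfamate transition state, and with the C1 oxygen trans to H2 only the benzylic CH2 hydrogens are within reach, so the alkene should form between C1 and Cα; the E geometry keeps ring E away from the peri C7–H.

Step 16
Reactants: 27 heptaisopropyl ether
Product: 28 (1E,2S,3S)-2-(3,5-dihydroxyphenyl)-3-(2,4-dihydroxyphenyl)-1-(4-hydroxy-3-methoxybenzylidene)-2,3-dihydro-1H-indene-4,6-diol
Conditions: BCl3 (excess), CH2Cl2, −78 → 0 °C; MeOH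
Reagents that add atoms: none
Why: Lewis acid dealkylation, in which BCl3 cleaves the secondary (isopropyl) aryl ethers well below the temperature needed for the methyl ether; low temperature and the absence of strong protic acid should keep the exocyclic alkene and both stereocentres in place.

**Compound list**

1 | 5-bromoresorcinol (5-bromobenzene-1,3-diol) | Oc1cc(O)cc(Br)c1 | starting material
2 | 1-bromo-3,5-diisopropoxybenzene | CC(C)Oc1cc(Br)cc(OC(C)C)c1 | intermediate
3 | 1-bromo-2-iodo-3,5-diisopropoxybenzene | CC(C)Oc1cc(Br)c(I)c(OC(C)C)c1 | intermediate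
4 | 2,4-dihydroxybenzaldehyde | O=Cc1ccc(O)cc1O | starting material
5 | 2-hydroxy-4-isopropoxybenzaldehyde | O=Cc1ccc(OC(C)C)cc1O | intermediate
6 | (2-bromo-4,6-diisopropoxyphenyl)magnesium chloride (formed in the flask) | CC(C)Oc1cc(Br)c([Mg]Cl)c(OC(C)C)c1 | intermediate
7 | 2-[(2-bromo-4,6-diisopropoxyphenyl)(hydroxy)methyl]-5-isopropoxyphenol (racemic) | OC(c1ccc(OC(C)C)cc1O)c1c(Br)cc(OC(C)C)cc1OC(C)C | intermediate
8 | 2-[(2-bromo-4,6-diisopropoxyphenyl)(4-methylbenzenesulfonyl)methyl]-5-isopropoxyphenol (racemic) | Cc1ccc(cc1)S(=O)(=O)C(c1ccc(OC(C)C)cc1O)c1c(Br)cc(OC(C)C)cc1OC(C)C | intermediate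
9 | (3,5-dihydroxyphenyl)acetic acid | OC(=O)Cc1cc(O)cc(O)c1 | starting material
10 | isopropyl 2-(3,5-diisopropoxyphenyl)acetate (formed in the flask) | CC(C)OC(=O)Cc1cc(OC(C)C)cc(OC(C)C)c1 | intermediate
11 | 2-(3,5-diisopropoxyphenyl)acetic acid | OC(=O)Cc1cc(OC(C)C)cc(OC(C)C)c1 | intermediate
12 | 2-(3,5-diisopropoxyphenyl)acetic pivalic anhydride (formed in the flask) | CC(C)(C)C(=O)OC(=O)Cc1cc(OC(C)C)cc(OC(C)C)c1 | intermediate
13 | (6E)-6-[(2-bromo-4,6-diisopropoxyphenyl)methylidene]-3-isopropoxycyclohexa-2,4-dien-1-one (formed in the flask) | O=C1C=C(OC(C)C)C=C/C1=C\c1c(Br)cc(OC(C)C)cc1OC(C)C | intermediate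
14 | (3R,4S)-4-(2-bromo-4,6-diisopropoxyphenyl)-3-(3,5-diisopropoxyphenyl)-7-isopropoxy-3,4-dihydro-2H-chromen-2-one (trans) | O=C1Oc2cc(OC(C)C)ccc2[C@@H](c2c(Br)cc(OC(C)C)cc2OC(C)C)[C@@H]1c1cc(OC(C)C)cc(OC(C)C)c1 | intermediate
15 | (2R,3S)-3-(2-bromo-4,6-diisopropoxyphenyl)-2-(3,5-diisopropoxyphenyl)-3-(2-hydroxy-4-isopropoxyphenyl)-1-(morpholin-4-yl)propan-1-one | O=C(N1CCOCC1)[C@@H](c1cc(OC(C)C)cc(OC(C)C)c1)[C@@H](c1ccc(OC(C)C)cc1O)c1c(Br)cc(OC(C)C)cc1OC(C)C | intermediate
16 | (2R,3S)-3-(2-bromo-4,6-diisopropoxyphenyl)-3-(2,4-diisopropoxyphenyl)-2-(3,5-diisopropoxyphenyl)-1-(morpholin-4-yl)propan-1-one | O=C(N1CCOCC1)[C@@H](c1cc(OC(C)C)cc(OC(C)C)c1)[C@@H](c1ccc(OC(C)C)cc1OC(C)C)c1c(Br)cc(OC(C)C)cc1OC(C)C | intermediate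
17 | aryllithium from 16, lithium in place of bromine (formed in the flask) | O=C(N1CCOCC1)[C@@H](c1cc(OC(C)C)cc(OC(C)C)c1)[C@@H](c1ccc(OC(C)C)cc1OC(C)C)c1c([Li])cc(OC(C)C)cc1OC(C)C | intermediate
18 | lithium alkoxide of the 1-morpholino-indan-1-ol, tetrahedral adduct, C1 undefined (formed in the flask) | [Li]OC1(N2CCOCC2)c2cc(OC(C)C)cc(OC(C)C)c2[C@H](c2ccc(OC(C)C)cc2OC(C)C)[C@@H]1c1cc(OC(C)C)cc(OC(C)C)c1 | intermediate
19 | (2R,3S)-3-(2,4-diisopropoxyphenyl)-2-(3,5-diisopropoxyphenyl)-4,6-diisopropoxy-2,3-dihydro-1H-inden-1-one (cis, formed in the flask) | O=C1c2cc(OC(C)C)cc(OC(C)C)c2[C@H](c2ccc(OC(C)C)cc2OC(C)C)[C@@H]1c1cc(OC(C)C)cc(OC(C)C)c1 | intermediate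
20 | (2S,3S)-3-(2,4-diisopropoxyphenyl)-2-(3,5-diisopropoxyphenyl)-4,6-diisopropoxy-2,3-dihydro-1H-inden-1-one (trans) | O=C1c2cc(OC(C)C)cc(OC(C)C)c2[C@H](c2ccc(OC(C)C)cc2OC(C)C)[C@H]1c1cc(OC(C)C)cc(OC(C)C)c1 | intermediate
21 | vanillin | COc1cc(C=O)ccc1O | starting material
22 | 4-isopropoxy-3-methoxybenzaldehyde | COc1cc(C=O)ccc1OC(C)C | intermediate
23 | (4-isopropoxy-3-methoxyphenyl)methanol | COc1cc(CO)ccc1OC(C)C | intermediate
24 | 4-(chloromethyl)-1-isopropoxy-2-methoxybenzene | COc1cc(CCl)ccc1OC(C)C | intermediate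
25 | (4-isopropoxy-3-methoxybenzyl)magnesium chloride (formed in the flask) | COc1cc(C[Mg]Cl)ccc1OC(C)C | intermediate
26 | (1R,2S,3S)-1-(4-isopropoxy-3-methoxybenzyl)-3-(2,4-diisopropoxyphenyl)-2-(3,5-diisopropoxyphenyl)-4,6-diisopropoxy-2,3-dihydro-1H-inden-1-ol | O[C@@]1(Cc2ccc(OC(C)C)c(OC)c2)c2cc(OC(C)C)cc(OC(C)C)c2[C@H](c2ccc(OC(C)C)cc2OC(C)C)[C@H]1c1cc(OC(C)C)cc(OC(C)C)c1 | intermediate
27 | (1E,2S,3S)-1-(4-isopropoxy-3-methoxybenzylidene)-3-(2,4-diisopropoxyphenyl)-2-(3,5-diisopropoxyphenyl)-4,6-diisopropoxy-2,3-dihydro-1H-indene | COc1cc(/C=C2/c3cc(OC(C)C)cc(OC(C)C)c3[C@H](c3ccc(OC(C)C)cc3OC(C)C)[C@H]2c2cc(OC(C)C)cc(OC(C)C)c2)ccc1OC(C)C | intermediate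
28 | (1E,2S,3S)-2-(3,5-dihydroxyphenyl)-3-(2,4-dihydroxyphenyl)-1-(4-hydroxy-3-methoxybenzylidene)-2,3-dihydro-1H-indene-4,6-diol (CNP0122890.1) | COc1cc(/C=C2/c3cc(O)cc(O)c3[C@H](c3ccc(O)cc3O)[C@H]2c2cc(O)cc(O)c2)ccc1O | target

**Totals**

Total step count: 16.
Longest linear sequence: 11 steps (steps 1, 2, 4, 5, 7, 8, 9, 10, 14, 15, 16, from 5-bromoresorcinol).

**Steps most likely to fail**

Step 7. Bond formation at a methide carbon flanked by a doubly ortho-substituted ring may be slow, so acylation of the phenol of 8 by 12 or self-condensation of the quinone methide could win. A competing syn approach would also give the opposite C3 configuration, and base epimerisation of that adduct would erode the enantiomeric purity of the trans lactone. Fallback, from 11 and 8, returning at 14: acid 11 is converted (t-BuCOCl, Et3N; then (R)-4-benzyloxazolidin-2-one, LiCl) into the imide (R)-4-benzyl-3-[2-(3,5-diisopropoxyphenyl)acetyl]oxazolidin-2-one F1. Its Z-sodium enolate (NaN(SiMe3)2, THF, −78 °C) is combined with 13, released from 8 by a further equivalent of the same base. Auxiliary-controlled Michael addition on the enolate face remote from the benzyl group should give the open adduct (R)-4-benzyl-3-[(2R,3S)-3-(2-bromo-4,6-diisopropoxyphenyl)-2-(3,5-diisopropoxyphenyl)-3-(2-hydroxy-4-isopropoxyphenyl)propanoyl]oxazolidin-2-one F2. On warming, its phenoxide closes onto the exocyclic imide carbonyl and expels the auxiliary to give 14. The auxiliary antipode follows the same topicity argument as the catalyst.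

Step 15. Regiocontrol of the elimination may be lost, through ionisation to the C1 cation or through syn elimination in a minor C1 epimer of 26. Either would move the double bond into the five-membered ring or scramble its geometry. Fallback, from 20 and 25, returning at 27: two equivalents of 25 and Cp2TiCl2 (THF, 0 °C) give bis(cyclopentadienyl)bis(4-isopropoxy-3-methoxybenzyl)titanium F3. Heating F3 with ketone 20 in toluene at 55 °C (Petasis benzylidenation: α-elimination to the titanium benzylidene, cycloaddition to the carbonyl, cycloreversion) converts C1=O directly into C1=Cα. The alkene can then lie only in the exocyclic position, and the E isomer is expected for the same peri reason.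

Step 10. Proton transfer from the benzylic amide α-C–H to t-BuLi or to the aryllithium (loss of bromine without ring closure), or direct attack of t-BuLi on the amide, may compete with cyclisation. Fallback, from 16, returning at 20: reduction with i-Bu2AlH (THF, −78 °C) gives (2R,3S)-3-(2-bromo-4,6-diisopropoxyphenyl)-3-(2,4-diisopropoxyphenyl)-2-(3,5-diisopropoxyphenyl)propanal F4. Methylenation with Ph3P=CH2 gives (3R,4S)-4-(2-bromo-4,6-diisopropoxyphenyl)-4-(2,4-diisopropoxyphenyl)-3-(3,5-diisopropoxyphenyl)but-1-ene F5. An intramolecular Heck reaction (Pd(OAc)2, PPh3, Et3N, DMF, 90 °C; 5-exo-trig, β-hydride loss possible only from C1–H) closes ring B to (2R,3S)-1-methylene-3-(2,4-diisopropoxyphenyl)-2-(3,5-diisopropoxyphenyl)-4,6-diisopropoxy-2,3-dihydro-1H-indene F6. Oxidative cleavage (OsO4 cat., NaIO4, dioxane/H2O) gives 19, and DBU equilibration as in step 10 gives 20.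

**Further compounds**

F1 | step 7 | (R)-4-benzyl-3-[2-(3,5-diisopropoxyphenyl)acetyl]oxazolidin-2-one | O=C(Cc1cc(OC(C)C)cc(OC(C)C)c1)N1[C@H](Cc2ccccc2)COC1=O
F2 | step 7 | (R)-4-benzyl-3-[(2R,3S)-3-(2-bromo-4,6-diisopropoxyphenyl)-2-(3,5-diisopropoxyphenyl)-3-(2-hydroxy-4-isopropoxyphenyl)propanoyl]oxazolidin-2-one | O=C([C@@H](c1cc(OC(C)C)cc(OC(C)C)c1)[C@@H](c1ccc(OC(C)C)cc1O)c1c(Br)cc(OC(C)C)cc1OC(C)C)N1[C@H](Cc2ccccc2)COC1=O
F3 | step 15 | bis(cyclopentadienyl)bis(4-isopropoxy-3-methoxybenzyl)titanium | COc1cc(C[Ti](Cc2ccc(OC(C)C)c(OC)c2)(C2C=CC=C2)C2C=CC=C2)ccc1OC(C)C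
F4 | step 10 | (2R,3S)-3-(2-bromo-4,6-diisopropoxyphenyl)-3-(2,4-diisopropoxyphenyl)-2-(3,5-diisopropoxyphenyl)propanal | O=C[C@@H](c1cc(OC(C)C)cc(OC(C)C)c1)[C@@H](c1ccc(OC(C)C)cc1OC(C)C)c1c(Br)cc(OC(C)C)cc1OC(C)C
F5 | step 10 | (3R,4S)-4-(2-bromo-4,6-diisopropoxyphenyl)-4-(2,4-diisopropoxyphenyl)-3-(3,5-diisopropoxyphenyl)but-1-ene | C=C[C@@H](c1cc(OC(C)C)cc(OC(C)C)c1)[C@@H](c1ccc(OC(C)C)cc1OC(C)C)c1c(Br)cc(OC(C)C)cc1OC(C)C
F6 | step 10 | (2R,3S)-1-methylene-3-(2,4-diisopropoxyphenyl)-2-(3,5-diisopropoxyphenyl)-4,6-diisopropoxy-2,3-dihydro-1H-indene | C=C1c2cc(OC(C)C)cc(OC(C)C)c2[C@H](c2ccc(OC(C)C)cc2OC(C)C)[C@@H]1c1cc(OC(C)C)cc(OC(C)C)c1
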